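Rings A and C are made last and together. In each, the C2(O)–C3(CH2)–C4(O)–C5(CH3) segment is the imprint of a 2,4-disubstituted cyclohexane-1,3-dione, and C1 (butanoyl) with C6 (OCH3) is a two-carbon alkyne unit. A ring B-centred bis(1-benzyloxy-3-silyloxycyclohexa-1,3-diene) therefore takes up two molecules of 1-methoxyhex-1-yn-3-one, forming C1–C2 and C5–C6 on both flanks, and loses ethene twice, so that both fully substituted arenes appear in one operation with the methyl ether already in position. The precursor is 1,3,5-tris(benzyloxy)benzene bearing two dienylmethyl arms. The (S)-2-methylbutanoyl group enters afterwards at ring B C5, the only free position.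

Key step: step 9

Remark: the (S) centre comes from (S)-2-methylbutanoic acid and is attached after the cycloaddition, on the still fully protected trimer, so it never meets amide bases or a strong Lewis acid; the two C6 centres made in step 5 are transient and are drawn without configuration.

Step 1
Reactants: 1 phloroglucinol
Product: 3 2,4,6-trihydroxybenzene-1,3-dicarbaldehyde, via bis(iminium) dichloride 2 (not isolated)
Conditions: POCl3 (2.5 equiv), DMF, 1,4-dioxane, 0 °C → rt; then H2O, rt
Reagents that add atoms: N,N-dimethylformamide CN(C)C=O; water O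
Why: Vilsmeier–Haack formylation, in which the very nucleophilic triol should take up two chloroiminium electrophiles (the third position being deactivated by the two iminium groups) and aqueous hydrolysis releases the dialdehyde.

Step 2
Reactants: 3 2,4,6-trihydroxybenzene-1,3-dicarbaldehyde
Product: 4 2,4,6-tris(benzyloxy)benzene-1,3-dicarbaldehyde
Conditions: BnBr (3.6 equiv), K2CO3 (4.5 equiv), DMF, 60 °C
Reagents that add atoms: benzyl bromide BrCc1ccccc1
Why: Williamson ether synthesis, in which the three phenols acidified by the ortho formyl groups should be O-benzylated while the electron-poor ring is a weak carbon nucleophile.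

Step 3
Reactants: 4 2,4,6-tris(benzyloxy)benzene-1,3-dicarbaldehyde; 5 cyclohexane-1,3-dione
Product: 7 2,2'-{[2,4,6-tris(benzyloxy)-1,3-phenylene]bis(methylene)}bis(cyclohexane-1,3-dione), via bis(alkylidene) intermediate 6 (not isolated)
Conditions: 5 (2.2 equiv), diethyl 2,6-dimethyl-1,4-dihydropyridine-3,5-dicarboxylate (2.2 equiv), L-proline (20 mol%), CH2Cl2, rt
Reagents that add atoms: none
Why: organocatalytic three-component reductive alkylation (Knoevenagel condensation, then transfer hydrogenation by the Hantzsch ester), in which each alkylidene-dione arm is reduced as soon as it forms, so a second dione should not add to it.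

Step 4
Reactants: 7 2,2'-{[2,4,6-tris(benzyloxy)-1,3-phenylene]bis(methylene)}bis(cyclohexane-1,3-dione)
Product: 8 2,2'-{[2,4,6-tris(benzyloxy)-1,3-phenylene]bis(methylene)}bis[3-(benzyloxy)cyclohex-2-en-1-one]
Conditions: BnOH (2.4 equiv), PPh3 (2.4 equiv), DIAD (2.4 equiv), THF, 0 °C → rt
Reagents that add atoms: benzyl alcohol OCc1ccccc1
Why: Mitsunobu etherification of the acidic dione enols, in which the enol oxygen displaces the benzyloxyphosphonium ion to give the vinylogous benzyl esters, while attack through C2 would have to build a crowded quaternary centre.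

Step 5
Reactants: 8 2,2'-{[2,4,6-tris(benzyloxy)-1,3-phenylene]bis(methylene)}bis[3-(benzyloxy)cyclohex-2-en-1-one]
Product: 10 2,2'-{[2,4,6-tris(benzyloxy)-1,3-phenylene]bis(methylene)}bis[3-(benzyloxy)-6-methylcyclohex-2-en-1-one], via dilithium bis(dienolate) 9 (not isolated)
Conditions: LiN(iPr)2 (2.3 equiv), THF, −78 °C; then MeI (5 equiv), −78 → −20 °C
Reagents that add atoms: iodomethane CI
Why: Stork–Danheiser kinetic alpha-prime alkylation of the vinylogous esters, in which the cross-conjugated C6 enolates are methylated once each; the two new C6 stereocentres form without control as a diastereomer mixture, which is harmless because both are flattened in step 6.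

Step 6
Reactants: 10 2,2'-{[2,4,6-tris(benzyloxy)-1,3-phenylene]bis(methylene)}bis[3-(benzyloxy)-6-methylcyclohex-2-en-1-one]
Product: 12 1,3,5-tris(benzyloxy)-2,4-bis{[2-(benzyloxy)-6-(tert-butyldimethylsilyloxy)-5-methylcyclohexa-1,5-dien-1-yl]methyl}benzene, via dilithium bis(dienolate) 11 (not isolated)
Conditions: LiN(iPr)2 (2.5 equiv), THF, −78 °C; then TBSCl (3 equiv), DMPU, −78 → 0 °C; non-aqueous work-up
Reagents that add atoms: tert-butyldimethylsilyl chloride CC(C)(C)[Si](C)(C)Cl
Why: kinetic enolisation and O-silylation (silyl enol ether formation), in which the remaining C6–H is again the kinetic site, so each arm should become a 1-benzyloxy-3-silyloxycyclohexa-1,3-diene with the methyl group on a diene terminus and the C6 stereocentres disappear.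

Step 7
Reactants: 13 butanoyl chloride
Product: 14 N-methoxy-N-methylbutanamide
Conditions: MeNHOMe·HCl (1.1 equiv), Et3N (2.2 equiv), CH2Cl2, 0 °C → rt
Reagents that add atoms: N,O-dimethylhydroxylamine hydrochloride CNOC.Cl
Why: acylation of an amine by an acid chloride (Weinreb amide formation), a routine amide synthesis.

Step 8
Reactants: 15 2-chloro-1,1-dimethoxyethane; 14 N-methoxy-N-methylbutanamide
Product: 17 1-methoxyhex-1-yn-3-one, via lithium methoxyacetylide 16 (not isolated)
Conditions: 15 (1.3 equiv), LiNEt2 (4.0 equiv), THF, 0 °C; then 14 (1.0 equiv), −78 → 0 °C; pH 7 buffer (NaH2PO4/Na2HPO4), cold work-up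
Reagents that add atoms: none
Why: double elimination of the chloroacetal by the lithium amide gives the lithium alkoxyacetylide, which adds once to the Weinreb amide (Weinreb ketone synthesis) because the chelated tetrahedral adduct releases the ynone only on neutral work-up.

Step 9
Reactants: 12 1,3,5-tris(benzyloxy)-2,4-bis{[2-(benzyloxy)-6-(tert-butyldimethylsilyloxy)-5-methylcyclohexa-1,5-dien-1-yl]methyl}benzene; 17 1-methoxyhex-1-yn-3-one
Product: 19 1,1'-{[2,4,6-tris(benzyloxy)-1,3-phenylene]bis[methylene(2-benzyloxy-4-(tert-butyldimethylsilyloxy)-6-methoxy-5-methyl-3,1-phenylene)]}bis(butan-1-one), via bis(bicyclooctadiene) cycloadduct 18 (not isolated)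
Conditions: 17 (6 equiv), o-xylene (1 M in 12), 2,6-di-tert-butyl-4-methylphenol (5 mol%), sealed tube, 150 °C
Reagents that add atoms: none
Why: Proposed new method: each cyclohexa-1,3-diene, locked s-cis by its ring, should undergo a thermal, asynchronous (4+2) cycloaddition with the ynone to a bicyclo[2.2.2]octa-2,5-diene that then expels its CH2–CH2 bridge as ethene in a retro-(4+2) step driven by aromatisation and gas loss; the closest known reaction type is the Alder–Rickert reaction of 1,3-dioxygenated cyclohexa-1,3-dienes with acetylenic ketones and esters, and the new element is a push-pull beta-methoxy ynone meeting a fully substituted diene. Ring A and ring C are each closed by an intermolecular (4+2) annulation that joins C1–C2 and C5–C6, the other four ring atoms coming from the dione-derived ring. No stereocentre is created that survives, since the bridgehead centres of 18 are destroyed when ethene leaves. The step needs regioselectivity, and the diene supplies it: the 3-silyloxy group, reinforced by the vinylogous 1-benzyloxy group, makes the methyl-bearing terminus the nucleophilic end, which bonds to the OCH3-bearing beta carbon of the ynone, so the benzyloxy-bearing terminus bonds to the acyl-bearing alpha carbon. The O-methyl group offers no hydrogen for the retro-ene fragmentation to a ketene that limits higher alkoxyalkynes on heating, and a large excess of 17 at high concentration should offset its low dienophilicity. The two flanks are identical and react independently, so no selectivity between them is needed.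

Step 10
Reactants: 19 1,1'-{[2,4,6-tris(benzyloxy)-1,3-phenylene]bis[methylene(2-benzyloxy-4-(tert-butyldimethylsilyloxy)-6-methoxy-5-methyl-3,1-phenylene)]}bis(butan-1-one); 20 (S)-2-methylbutanoic acid
Product: 22 1,1'-{[2,4,6-tris(benzyloxy)-5-((2S)-2-methylbutanoyl)-1,3-phenylene]bis[methylene(2-benzyloxy-4-(tert-butyldimethylsilyloxy)-6-methoxy-5-methyl-3,1-phenylene)]}bis(butan-1-one), via mixed trifluoroacetic anhydride 21 (not isolated)
Conditions: 20 (3 equiv), TFAA (3 equiv), CH2Cl2, 0 °C, 30 min; then 19, 0 °C → rt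
Reagents that add atoms: none
Why: Friedel–Crafts acylation through a mixed trifluoroacetic anhydride without a Lewis acid, which should hit ring B C5 (ortho to two and para to one benzyloxy group, and the only unsubstituted position on an activated ring) and should carry the (S) centre of the acid over unchanged because neither base nor an enolising metal halide is present.

Step 11
Reactants: 22 1,1'-{[2,4,6-tris(benzyloxy)-5-((2S)-2-methylbutanoyl)-1,3-phenylene]bis[methylene(2-benzyloxy-4-(tert-butyldimethylsilyloxy)-6-methoxy-5-methyl-3,1-phenylene)]}bis(butan-1-one)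
Product: 23 1,1'-{[2,4,6-tris(benzyloxy)-5-((2S)-2-methylbutanoyl)-1,3-phenylene]bis[methylene(2-benzyloxy-4-hydroxy-6-methoxy-5-methyl-3,1-phenylene)]}bis(butan-1-one)
Conditions: Bu4NF (2.5 equiv), AcOH (2.5 equiv), THF, 0 °C
Reagents that add atoms: none
Why: fluoride-mediated cleavage of the two aryl silyl ethers, with acetic acid buffering the medium so that the alpha stereocentre of the hindered ring B ketone should not be enolised.

Step 12
Reactants: 23 1,1'-{[2,4,6-tris(benzyloxy)-5-((2S)-2-methylbutanoyl)-1,3-phenylene]bis[methylene(2-benzyloxy-4-hydroxy-6-methoxy-5-methyl-3,1-phenylene)]}bis(butan-1-one)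
Product: 24 agrimol B
Conditions: H2 (1 atm), 10% Pd/C, EtOAc–MeOH, rt
Reagents that add atoms: none
Why: catalytic hydrogenolysis of the five benzyl aryl ethers under neutral conditions, which should leave the hindered aryl ketones, the diarylmethane bridges, the methyl ethers and the (S) centre untouched.

Compound list
1 | phloroglucinol (benzene-1,3,5-triol) | Oc1cc(O)cc(O)c1 | starting material
2 | bis(iminium) dichloride: [(2,4,6-trihydroxy-1,3-phenylene)dimethanylylidene]bis(dimethylammonium) dichloride | C[N+](C)=Cc1c(O)cc(O)c(C=[N+](C)C)c1O.[Cl-].[Cl-] | intermediate (not isolated)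
3 | 2,4,6-trihydroxybenzene-1,3-dicarbaldehyde | O=Cc1c(O)cc(O)c(C=O)c1O | intermediate
4 | 2,4,6-tris(benzyloxy)benzene-1,3-dicarbaldehyde | O=Cc1c(OCc2ccccc2)cc(OCc2ccccc2)c(C=O)c1OCc1ccccc1 | intermediate
5 | cyclohexane-1,3-dione | O=C1CCCC(=O)C1 | starting material
6 | bis(alkylidene) intermediate: 2,2'-{[2,4,6-tris(benzyloxy)-1,3-phenylene]dimethanylylidene}bis(cyclohexane-1,3-dione), each arm reduced as it forms | O=C1CCCC(=O)C1=Cc1c(OCc2ccccc2)cc(OCc2ccccc2)c(C=C2C(=O)CCCC2=O)c1OCc1ccccc1 | intermediate (not isolated)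
7 | 2,2'-{[2,4,6-tris(benzyloxy)-1,3-phenylene]bis(methylene)}bis(cyclohexane-1,3-dione), drawn as the diketone, enolised in solution | O=C1CCCC(=O)C1Cc1c(OCc2ccccc2)cc(OCc2ccccc2)c(CC2C(=O)CCCC2=O)c1OCc1ccccc1 | intermediate
8 | 2,2'-{[2,4,6-tris(benzyloxy)-1,3-phenylene]bis(methylene)}bis[3-(benzyloxy)cyclohex-2-en-1-one] | O=C1CCCC(OCc2ccccc2)=C1Cc1c(OCc2ccccc2)cc(OCc2ccccc2)c(CC2=C(OCc3ccccc3)CCCC2=O)c1OCc1ccccc1 | intermediate
9 | dilithium bis(dienolate) of 8 (C1–O–Li, C1=C6 in each arm) | [Li]OC1=CCCC(OCc2ccccc2)=C1Cc1c(OCc2ccccc2)cc(OCc2ccccc2)c(CC2=C(OCc3ccccc3)CCC=C2O[Li])c1OCc1ccccc1 | intermediate (not isolated)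
10 | 2,2'-{[2,4,6-tris(benzyloxy)-1,3-phenylene]bis(methylene)}bis[3-(benzyloxy)-6-methylcyclohex-2-en-1-one], diastereomer mixture at the two C6 centres | CC1CCC(OCc2ccccc2)=C(Cc2c(OCc3ccccc3)cc(OCc3ccccc3)c(CC3=C(OCc4ccccc4)CCC(C)C3=O)c2OCc2ccccc2)C1=O | intermediate
11 | dilithium bis(dienolate) of 10 | [Li]OC1=C(C)CCC(OCc2ccccc2)=C1Cc1c(OCc2ccccc2)cc(OCc2ccccc2)c(CC2=C(OCc3ccccc3)CCC(C)=C2O[Li])c1OCc1ccccc1 | intermediate (not isolated)
12 | bis-diene: 1,3,5-tris(benzyloxy)-2,4-bis{[2-(benzyloxy)-6-(tert-butyldimethylsilyloxy)-5-methylcyclohexa-1,5-dien-1-yl]methyl}benzene | CC(C)(C)[Si](C)(C)OC1=C(C)CCC(OCc2ccccc2)=C1Cc1c(OCc2ccccc2)cc(OCc2ccccc2)c(CC2=C(OCc3ccccc3)CCC(C)=C2O[Si](C)(C)C(C)(C)C)c1OCc1ccccc1 | intermediate (key-step precursor)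
13 | butanoyl chloride | CCCC(Cl)=O | starting material
14 | N-methoxy-N-methylbutanamide | CCCC(=O)N(C)OC | intermediate
15 | 2-chloro-1,1-dimethoxyethane | COC(CCl)OC | starting material
16 | lithium methoxyacetylide | [Li]C#COC | intermediate (not isolated)
17 | 1-methoxyhex-1-yn-3-one | CCCC(=O)C#COC | intermediate
18 | bis(bicyclo[2.2.2]octa-2,5-diene) cycloadduct: each arm has bridgeheads bearing CH3 and OBn, one alkene C(OTBS)=C(CH2Ar), one alkene C(OCH3)=C(butanoyl) and a CH2–CH2 bridge; transient bridgehead stereocentres not specified | C(C2=C(O[Si](C)(C)C(C)(C)C)C3(C)CCC2(OCc2ccccc2)C(C(=O)CCC)=C3OC)c1c(OCc2ccccc2)cc(OCc2ccccc2)c(CC2=C(O[Si](C)(C)C(C)(C)C)C3(C)CCC2(OCc2ccccc2)C(C(=O)CCC)=C3OC)c1OCc1ccccc1 | intermediate (not isolated)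
19 | protected trimer: ring B 1,3,5-tris(benzyloxy) with C5–H; rings A and C each 1-butanoyl, 2-OBn, 3-CH2 (to ring B), 4-OTBS, 5-CH3, 6-OCH3 | CCCC(=O)c1c(OC)c(C)c(O[Si](C)(C)C(C)(C)C)c(Cc2c(OCc3ccccc3)cc(OCc3ccccc3)c(Cc3c(OCc4ccccc4)c(C(=O)CCC)c(OC)c(C)c3O[Si](C)(C)C(C)(C)C)c2OCc2ccccc2)c1OCc1ccccc1 | intermediate (key-step product)
20 | (S)-2-methylbutanoic acid | CC[C@H](C)C(O)=O | starting material
21 | (S)-2-methylbutanoic trifluoroacetic anhydride | CC[C@H](C)C(=O)OC(=O)C(F)(F)F | intermediate (not isolated)
22 | protected trimer carrying (S)-2-methylbutanoyl at ring B C5 | CCCC(=O)c1c(OC)c(C)c(O[Si](C)(C)C(C)(C)C)c(Cc2c(OCc3ccccc3)c(C(=O)[C@@H](C)CC)c(OCc3ccccc3)c(Cc3c(OCc4ccccc4)c(C(=O)CCC)c(OC)c(C)c3O[Si](C)(C)C(C)(C)C)c2OCc2ccccc2)c1OCc1ccccc1 | intermediate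
23 | pentabenzyl ether of agrimol B (ring A and ring C C4–OH free, (S) side chain) | CCCC(=O)c1c(OC)c(C)c(O)c(Cc2c(OCc3ccccc3)c(C(=O)[C@@H](C)CC)c(OCc3ccccc3)c(Cc3c(OCc4ccccc4)c(C(=O)CCC)c(OC)c(C)c3O)c2OCc2ccccc2)c1OCc1ccccc1 | intermediate
24 | agrimol B, (S) configuration at the 2-methylbutanoyl alpha carbon | CCCC(=O)c1c(O)c(Cc2c(O)c(Cc3c(O)c(C)c(OC)c(C(=O)CCC)c3O)c(O)c(C(=O)[C@@H](C)CC)c2O)c(O)c(C)c1OC | target

Total step count: 12
Longest linear sequence: 10 steps (steps 1–6 and 9–12)

Steps most likely to fail

Step 9. The donor-substituted alkyne may be too electron-rich to engage the tetrasubstituted diene before the silyl dienol ether degrades or the ynone oligomerises. Bond formation may also stop after the first C–C bond without ring closure, or only one flank may react. The fallback sets out from 12 and comes back at 19, replacing the push-pull ynone by a halo-ynone, a dienophile class with Diels–Alder precedent. Commercial hex-1-yn-3-ol (CCCC(O)C#C) is brominated at the alkyne terminus (NBS, AgNO3 cat., acetone) to 1-bromohex-1-yn-3-ol F1 and oxidised (MnO2, CH2Cl2) to 1-bromohex-1-yn-3-one F2. Heating 12 with F2 in toluene at 110–130 °C should give, through the bis(bicyclooctadiene) cycloadduct F3 and loss of ethene, the bis(aryl bromide) F4 with the same orientation, because bromine does not change which alkyne carbon is the beta carbon. Ullmann-type methoxylation (NaOMe, CuI cat., MeOH–DMF, 100 °C) should exchange both bromides, which sit ortho to an acyl group, and strip the aryl silyl ethers at the same time, giving the bis(phenol) F5. Resilylation (TBSCl, imidazole, DMF) then returns to 19.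

Step 10. Trifluoroacetic acid set free during the acylation may strip silyl or benzyl groups or cut the diarylmethane links, the ring may take up a trifluoroacetyl group instead, or the crowded position may not react. The fallback sets out from 19 and comes back at 24, acylating after deprotection instead of before. Hydrogenolysis (H2, 10% Pd/C, EtOAc–MeOH) gives the pentaphenol bis(silyl ether) F6, and HF·pyridine in THF gives the heptaphenol F7. Acid 20 is converted with oxalyl chloride (cat. DMF, CH2Cl2) to (S)-2-methylbutanoyl chloride F8. Friedel–Crafts acylation of F7 with F8 and AlCl3 in CH2Cl2–PhNO2 at 0 °C should again be confined to ring B C5, the only free nuclear position. The low temperature is meant to spare the methyl ethers ortho to the ketones and the stereocentre.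

Step 4. The enol may be alkylated at carbon C2 instead of at oxygen, or only one of the two dione units may be etherified. The fallback sets out from 7 and comes back at 8 by way of the vinylogous acid chloride. Oxalyl chloride (cat. DMF, CH2Cl2, 0 °C) should convert each dione into a 3-chloroenone, giving the bis(3-chlorocyclohex-2-enone) F9. Addition–elimination with sodium benzyloxide (BnOH, NaH, THF, 0 °C) then places the benzyloxy groups on oxygen only and gives 8.

Further compounds
F1 | step 9 | 1-bromohex-1-yn-3-ol (racemic) | CCCC(O)C#CBr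
F2 | step 9 | 1-bromohex-1-yn-3-one | CCCC(=O)C#CBr
F3 | step 9 | bis(bicyclo[2.2.2]octa-2,5-diene) cycloadduct with C(Br)=C(butanoyl) alkenes (formed in the flask) | C(C2=C(O[Si](C)(C)C(C)(C)C)C3(C)CCC2(OCc2ccccc2)C(C(=O)CCC)=C3Br)c1c(OCc2ccccc2)cc(OCc2ccccc2)c(CC2=C(O[Si](C)(C)C(C)(C)C)C3(C)CCC2(OCc2ccccc2)C(C(=O)CCC)=C3Br)c1OCc1ccccc1
F4 | step 9 | bis(aryl bromide) analogue of 19 (Br in place of OCH3 at C6 of rings A and C) | CCCC(=O)c1c(Br)c(C)c(O[Si](C)(C)C(C)(C)C)c(Cc2c(OCc3ccccc3)cc(OCc3ccccc3)c(Cc3c(OCc4ccccc4)c(C(=O)CCC)c(Br)c(C)c3O[Si](C)(C)C(C)(C)C)c2OCc2ccccc2)c1OCc1ccccc1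
F5 | step 9 | bis(phenol): 19 without its two silyl groups | CCCC(=O)c1c(OC)c(C)c(O)c(Cc2c(OCc3ccccc3)cc(OCc3ccccc3)c(Cc3c(OCc4ccccc4)c(C(=O)CCC)c(OC)c(C)c3O)c2OCc2ccccc2)c1OCc1ccccc1
F6 | step 10 | pentaphenol bis(silyl ether): 19 without its five benzyl groups | CCCC(=O)c1c(OC)c(C)c(O[Si](C)(C)C(C)(C)C)c(Cc2c(O)cc(O)c(Cc3c(O)c(C(=O)CCC)c(OC)c(C)c3O[Si](C)(C)C(C)(C)C)c2O)c1O
F7 | step 10 | heptaphenol: agrimol B lacking the ring B acyl group | CCCC(=O)c1c(OC)c(C)c(O)c(Cc2c(O)cc(O)c(Cc3c(O)c(C(=O)CCC)c(OC)c(C)c3O)c2O)c1O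
F8 | step 10 | (S)-2-methylbutanoyl chloride | CC[C@H](C)C(Cl)=O
F9 | step 4 | 2,2'-{[2,4,6-tris(benzyloxy)-1,3-phenylene]bis(methylene)}bis(3-chlorocyclohex-2-en-1-one) | O=C1CCCC(Cl)=C1Cc1c(OCc2ccccc2)cc(OCc2ccccc2)c(CC2=C(Cl)CCCC2=O)c1OCc1ccccc1
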